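**Strategy.** Everything rests on cutting ring A of the upper epiafzelechin unit away from its pyran ring C at O1–C8a and C4a–C4. The key step exploits that C8a and C4a are adjacent carbons of aromatic ring A, hence the two ends of an aryne, while O1–C2–C3–C4 is a glycolate aldol pattern. In one operation the C2 alkoxide of an acyclic, Evans-derived Weinreb amide adds to 3,5-bis(benzyloxy)benzyne and the resulting C4a carbanion acylates C4, closing ring C as the 2,3-cis flavan-4-one. Reduction, 4β→8 Friedel–Crafts coupling with benzylated (−)-epigallocatechin and hydrogenolysis finish the route.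

Key step: step 6

Remark on the chemistry (assumption): compounds 1, 6, 7, 10 and 21 are taken as commercial; alcohol 20 is drawn as its expected 3,4-cis epimer, and because C4 is ionized in step 9 either epimer would serve equally.

**Step 1**
Reactants: 1 3,5-bis(benzyloxy)phenol
Product: 2 3,5-bis(benzyloxy)-2-bromophenol
Conditions: NBS (1.0 equiv), CH2Cl2, −78 °C to 0 °C
Reagents that add atoms: N-bromosuccinimide, O=C1CCC(=O)N1Br
Why: Electrophilic aromatic bromination, in which the two equivalent positions ortho to the free hydroxyl should react in preference to C4, which is flanked by two benzyloxy groups.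

**Step 2**
Reactants: 2 3,5-bis(benzyloxy)-2-bromophenol
Product: 5 3,5-bis(benzyloxy)-2-(trimethylsilyl)phenyl trifluoromethanesulfonate, via silyl ether 3 (not isolated), via lithium phenolate 4 (not isolated)
Conditions: HMDS, THF, 65 °C, then concentrate; n-BuLi, THF, −100 °C to −78 °C; Tf2O, −100 °C to rt
Reagents that add atoms: hexamethyldisilazane, C[Si](C)(C)N[Si](C)(C)C; trifluoromethanesulfonic anhydride, O=S(=O)(OS(=O)(=O)C(F)(F)F)C(F)(F)F
Why: O-silylation, bromine–lithium exchange and retro-Brook (1,3 O-to-C) silyl migration should give the C-silyl lithium phenolate, which is triflated in the same flask, the standard entry to Kobayashi aryne precursors.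

**Step 3**
Reactants: 6 (S)-4-benzyloxazolidin-2-one; 7 (benzyloxy)acetyl chloride
Product: 9 (S)-4-benzyl-3-[(benzyloxy)acetyl]oxazolidin-2-one, via N-lithio oxazolidinone 8 (not isolated)
Conditions: n-BuLi, THF, −78 °C; then 7, −78 °C to 0 °C
Reagents that add atoms: none
Why: N-acylation of the lithiated Evans oxazolidinone by an acid chloride.

**Step 4**
Reactants: 9 (S)-4-benzyl-3-[(benzyloxy)acetyl]oxazolidin-2-one; 10 4-(benzyloxy)benzaldehyde
Product: 13 (S)-4-benzyl-3-[(2S,3R)-2-(benzyloxy)-3-[4-(benzyloxy)phenyl]-3-hydroxypropanoyl]oxazolidin-2-one, via boron enolate 11 (not isolated), via boron aldolate 12 (not isolated)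
Conditions: n-Bu2BOTf, Et3N, CH2Cl2, −78 °C to 0 °C; then 10, −78 °C to 0 °C; H2O2, MeOH, pH 7 buffer, 0 °C
Reagents that add atoms: none
Why: Evans syn-aldol reaction, in which the (Z)-boron enolate reacts through a Zimmerman–Traxler chair whose one face is blocked by the auxiliary benzyl group, setting the (2S,3R) syn pair that becomes C3 and C2 of the upper flavan unit.

**Step 5**
Reactants: 13 (S)-4-benzyl-3-[(2S,3R)-2-(benzyloxy)-3-[4-(benzyloxy)phenyl]-3-hydroxypropanoyl]oxazolidin-2-one
Product: 14 (2S,3R)-2-(benzyloxy)-3-[4-(benzyloxy)phenyl]-3-hydroxy-N-methoxy-N-methylpropanamide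
Conditions: AlMe3, MeNH(OMe)·HCl, CH2Cl2, 0 °C to rt; cold 0.5 M HCl work-up
Reagents that add atoms: N,O-dimethylhydroxylamine hydrochloride, CNOC.Cl
Why: Aluminium amide transamination of the imide (Weinreb amide formation), assisted by the free β-hydroxyl, should remove the auxiliary without touching either stereocenter.

**Step 6**
Reactants: 14 (2S,3R)-2-(benzyloxy)-3-[4-(benzyloxy)phenyl]-3-hydroxy-N-methoxy-N-methylpropanamide; 5 3,5-bis(benzyloxy)-2-(trimethylsilyl)phenyl trifluoromethanesulfonate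
Product: 19 (2R,3S)-3,5,7-tris(benzyloxy)-2-[4-(benzyloxy)phenyl]chroman-4-one (2,3-cis), via sodium alkoxide 15 (not isolated), via aryne 16 (not isolated), via aryl carbanion 17 (not isolated), via tetrahedral adduct 18 (not isolated)
Conditions: NaH (1.05 equiv), THF, 0 °C; then 5 (1.5 equiv), KF, 18-crown-6, THF, 0 °C to rt; AcOH quench at 0 °C
Reagents that add atoms: none
Why: Proposed new method: alkoxide 15 should add to aryne 16 at the aryne carbon remote from the neighbouring benzyloxy group (forming O1–C8a), and the aryl carbanion 17 thus placed at the future C4a should attack the Weinreb amide carbonyl (forming C4a–C4) to give the chelated adduct 18, which collapses to ketone 19 only on quench; because hydrogen has left the flask and no proton source remains, intramolecular acylation is the fast exit for the carbanion. The closest known reaction type is the aryne annulation of salicylates to xanthones (phenoxide addition to an aryne, then acylation of the aryl anion by an ester), here extended to a secondary alkoxide and a Weinreb amide. Ring C is closed by the second bond in a 6-exo-trig addition of C4a to the C4 carbonyl. No new stereocenter survives the step, since C4 ends as a carbonyl carbon; C2 is retained because its C–O bond is never broken, and C3 is shielded from enolization while the carbonyl stays masked in 18. The step needs regioselectivity in the aryne addition, secured by the inductive and distortion effect of the benzyloxy group next to the aryne, and it needs O-arylation to outrun retro-aldol cleavage, secured by the poor leaving-group ability of an amide enolate.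

**Step 7**
Reactants: 19 (2R,3S)-3,5,7-tris(benzyloxy)-2-[4-(benzyloxy)phenyl]chroman-4-one
Product: 20 (2R,3R,4R)-3,5,7-tris(benzyloxy)-2-[4-(benzyloxy)phenyl]chroman-4-ol
Conditions: NaBH4, CeCl3·7H2O, MeOH/THF, −40 °C to 0 °C
Reagents that add atoms: none
Why: Luche reduction, whose weakly basic medium should reduce the aryl ketone without enolizing C3 and deliver hydride anti to the axial C3 benzyloxy group to give mainly the 3,4-cis alcohol.

**Step 8**
Reactants: 21 (−)-epigallocatechin
Product: 22 5,7,3',4',5'-penta-O-benzyl-(−)-epigallocatechin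
Conditions: BnBr, K2CO3, DMF, 0 °C to rt, argon
Reagents that add atoms: benzyl bromide, BrCc1ccccc1
Why: Williamson etherification, in which K2CO3 should benzylate the five acidic phenols selectively and leave the secondary C3 hydroxyl free.

**Step 9**
Reactants: 20 (2R,3R,4R)-3,5,7-tris(benzyloxy)-2-[4-(benzyloxy)phenyl]chroman-4-ol; 22 5,7,3',4',5'-penta-O-benzyl-(−)-epigallocatechin (4 equiv)
Product: 24 (2R,3R)-5,7-bis(benzyloxy)-8-[(2R,3R,4R)-3,5,7-tris(benzyloxy)-2-[4-(benzyloxy)phenyl]chroman-4-yl]-2-[3,4,5-tris(benzyloxy)phenyl]chroman-3-ol, via C4 cation 23 (not isolated)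
Conditions: TMSOTf (catalytic), 4 Å molecular sieves, CH2Cl2, −78 °C to −30 °C; Et3N quench
Reagents that add atoms: none
Why: Lewis acid ionization of the doubly activated benzylic alcohol should give cation 23 with loss of water (taken up by the sieves), which C8 of 22 traps in a Friedel–Crafts alkylation from the face anti to the C3 benzyloxy group, setting the 4R (4β, 3,4-trans) center, while the excess of 22 suppresses oligomerization.

**Step 10**
Reactants: 24 nona-O-benzyl epiafzelechin-(4β→8)-epigallocatechin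
Product: 25 epiafzelechin-(4β→8)-epigallocatechin, (2R,3R)-8-[(2R,3R,4R)-3,5,7-trihydroxy-2-(4-hydroxyphenyl)chroman-4-yl]-2-(3,4,5-trihydroxyphenyl)chromane-3,5,7-triol
Conditions: H2 (1 atm), Pd(OH)2/C, THF/MeOH/H2O, rt
Reagents that add atoms: none
Why: Catalytic hydrogenolysis of the nine benzyl ethers under neutral conditions should leave the acid-labile interflavan bond and all five stereocenters untouched.

**Compound list**

1 | 3,5-bis(benzyloxy)phenol | Oc1cc(OCc2ccccc2)cc(OCc2ccccc2)c1 | starting material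
2 | 3,5-bis(benzyloxy)-2-bromophenol | Oc1cc(OCc2ccccc2)cc(OCc2ccccc2)c1Br | intermediate
3 | [3,5-bis(benzyloxy)-2-bromophenoxy]trimethylsilane | C[Si](C)(C)Oc1cc(OCc2ccccc2)cc(OCc2ccccc2)c1Br | intermediate
4 | lithium 3,5-bis(benzyloxy)-2-(trimethylsilyl)phenolate | [Li+].[O-]c1cc(OCc2ccccc2)cc(OCc2ccccc2)c1[Si](C)(C)C | intermediate
5 | 3,5-bis(benzyloxy)-2-(trimethylsilyl)phenyl trifluoromethanesulfonate | C[Si](C)(C)c1c(OS(=O)(=O)C(F)(F)F)cc(OCc2ccccc2)cc1OCc1ccccc1 | intermediate
6 | (S)-4-benzyloxazolidin-2-one | O=C1OC[C@H](Cc2ccccc2)N1 | starting material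
7 | (benzyloxy)acetyl chloride | O=C(Cl)COCc1ccccc1 | starting material
8 | lithium salt of (S)-4-benzyloxazolidin-2-one (N-lithio) | [Li+].O=C1OC[C@H](Cc2ccccc2)[N-]1 | intermediate
9 | (S)-4-benzyl-3-[(benzyloxy)acetyl]oxazolidin-2-one | O=C(COCc1ccccc1)N1C(=O)OC[C@@H]1Cc1ccccc1 | intermediate
10 | 4-(benzyloxy)benzaldehyde | O=Cc1ccc(OCc2ccccc2)cc1 | starting material
11 | (Z)-dibutylboron enolate of 9 | CCCCB(CCCC)O/C(=C\OCc1ccccc1)N1C(=O)OC[C@@H]1Cc1ccccc1 | intermediate
12 | dibutylboron aldolate of 13 | O=C(N1C(=O)OC[C@@H]1Cc1ccccc1)[C@@H](OCc1ccccc1)[C@H](OB(CCCC)CCCC)c1ccc(OCc2ccccc2)cc1 | intermediate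
13 | (S)-4-benzyl-3-[(2S,3R)-2-(benzyloxy)-3-[4-(benzyloxy)phenyl]-3-hydroxypropanoyl]oxazolidin-2-one | O=C(N1C(=O)OC[C@@H]1Cc1ccccc1)[C@@H](OCc1ccccc1)[C@H](O)c1ccc(OCc2ccccc2)cc1 | intermediate
14 | (2S,3R)-2-(benzyloxy)-3-[4-(benzyloxy)phenyl]-3-hydroxy-N-methoxy-N-methylpropanamide | CON(C)C(=O)[C@@H](OCc1ccccc1)[C@H](O)c1ccc(OCc2ccccc2)cc1 | intermediate
15 | sodium alkoxide of 14 | [Na+].CON(C)C(=O)[C@@H](OCc1ccccc1)[C@H]([O-])c1ccc(OCc2ccccc2)cc1 | intermediate
16 | 3,5-bis(benzyloxy)benzyne (1,2-didehydro-3,5-bis(benzyloxy)benzene) | C1(OCc2ccccc2)=CC(OCc2ccccc2)=CC#C1 | intermediate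
17 | sodium salt of the ortho-metalated aryl ether (carbanion at the future C4a) | [Na+].CON(C)C(=O)[C@@H](OCc1ccccc1)[C@H](Oc1cc(OCc2ccccc2)cc(OCc2ccccc2)[c-]1)c1ccc(OCc2ccccc2)cc1 | intermediate
18 | sodium (2R,3S)-3,5,7-tris(benzyloxy)-2-[4-(benzyloxy)phenyl]-4-[methoxy(methyl)amino]chroman-4-olate (C4 undefined) | [Na+].CON(C)C1([O-])c2c(OCc3ccccc3)cc(OCc3ccccc3)cc2O[C@H](c2ccc(OCc3ccccc3)cc2)[C@@H]1OCc1ccccc1 | intermediate
19 | (2R,3S)-3,5,7-tris(benzyloxy)-2-[4-(benzyloxy)phenyl]chroman-4-one (2,3-cis) | O=C1c2c(OCc3ccccc3)cc(OCc3ccccc3)cc2O[C@H](c2ccc(OCc3ccccc3)cc2)[C@@H]1OCc1ccccc1 | intermediate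
20 | (2R,3R,4R)-3,5,7-tris(benzyloxy)-2-[4-(benzyloxy)phenyl]chroman-4-ol | O[C@@H]1c2c(OCc3ccccc3)cc(OCc3ccccc3)cc2O[C@H](c2ccc(OCc3ccccc3)cc2)[C@@H]1OCc1ccccc1 | intermediate
21 | (−)-epigallocatechin, (2R,3R)-2-(3,4,5-trihydroxyphenyl)chromane-3,5,7-triol | Oc1cc(O)c2c(c1)O[C@H](c1cc(O)c(O)c(O)c1)[C@H](O)C2 | starting material
22 | 5,7,3',4',5'-penta-O-benzyl-(−)-epigallocatechin | C1c2c(OCc3ccccc3)cc(OCc3ccccc3)cc2O[C@H](c2cc(OCc3ccccc3)c(OCc3ccccc3)c(OCc3ccccc3)c2)[C@@H]1O | intermediate
23 | (2R,3R)-3,5,7-tris(benzyloxy)-2-[4-(benzyloxy)phenyl]chroman-4-ylium trifluoromethanesulfonate | c1ccccc1COc1ccc([C@H]2Oc3cc(OCc4ccccc4)cc(OCc4ccccc4)c3[CH+][C@H]2OCc2ccccc2)cc1.[O-]S(=O)(=O)C(F)(F)F | intermediate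
24 | nona-O-benzyl epiafzelechin-(4β→8)-epigallocatechin (lower-unit 3-OH free) | c1ccccc1COc1ccc([C@H]2Oc3cc(OCc4ccccc4)cc(OCc4ccccc4)c3[C@H](c3c(OCc4ccccc4)cc(OCc4ccccc4)c4c3O[C@H](c3cc(OCc5ccccc5)c(OCc5ccccc5)c(OCc5ccccc5)c3)[C@H](O)C4)[C@H]2OCc2ccccc2)cc1 | intermediate
25 | epiafzelechin-(4β→8)-epigallocatechin | Oc1ccc([C@H]2Oc3cc(O)cc(O)c3[C@H](c3c(O)cc(O)c4c3O[C@H](c3cc(O)c(O)c(O)c3)[C@H](O)C4)[C@H]2O)cc1 | target

**Step count and risks**

Total step count: 10. Longest linear sequence: 7 (steps 3, 4, 5, 6, 7, 9, 10).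

The three steps most likely to fail:

Step 6 (labelled step). The carbanion may be quenched by internal proton transfer before it acylates C4, the alkoxide may fragment by retro-aldol cleavage or transfer its acyl group between molecules, and early collapse of the tetrahedral adduct may allow epimerization at C3. The fallback uses known chemistry, sets out from 14 and comes back at 20. A Pd-catalysed C–O cross-coupling of 14 with commercial 1-bromo-3,5-bis(benzyloxy)benzene ([Pd(allyl)Cl]2, RockPhos, Cs2CO3, toluene, 90 °C) should give the aryl ether (2S,3R)-2-(benzyloxy)-3-[4-(benzyloxy)phenyl]-3-[3,5-bis(benzyloxy)phenoxy]-N-methoxy-N-methylpropanamide F1. Reduction of the Weinreb amide with i-Bu2AlH (THF, −78 °C) should give the aldehyde (2S,3R)-2-(benzyloxy)-3-[4-(benzyloxy)phenyl]-3-[3,5-bis(benzyloxy)phenoxy]propanal F2. An intramolecular Friedel–Crafts hydroxyalkylation (Sc(OTf)3 catalytic, CH2Cl2, −40 °C), in which either of the two equivalent ring positions ortho to the aryl ether oxygen attacks the aldehyde, should then close ring C and give 20, possibly together with its C4 epimer (2R,3R,4S)-3,5,7-tris(benzyloxy)-2-[4-(benzyloxy)phenyl]chroman-4-ol F3. The two alcohols need not be separated, because both should ionize to the same cation 23 in step 9, so that steps 6 and 7 are both replaced.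

Step 9. The C4 cation may attack ring A of a second molecule of 20 or of the product, leading to oligomerization, and ionization may be slowed by the water set free from the 4-hydroxyl. The fallback sets out from 20 and comes back at 25. Bromination with NBS (CH2Cl2, −78 °C) should cap the most nucleophilic ring A position and give (2R,3R,4R)-3,5,7-tris(benzyloxy)-2-[4-(benzyloxy)phenyl]-8-bromochroman-4-ol F4. Coupling with 22 under the conditions of step 9 should give the 8-bromo nona-O-benzyl epiafzelechin-(4β→8)-epigallocatechin F5. Hydrogenolysis (H2, Pd(OH)2/C, Et3N, THF/MeOH) should remove the nine benzyl groups and the bromine together to give 25.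

Step 1. Bromination may occur para to the hydroxyl (between the two benzyloxy groups) or twice. The fallback sets out from 1 and comes back at 5 by carbamate-directed ortho-metalation. Isopropyl isocyanate (Et3N catalytic, CH2Cl2) should give 3,5-bis(benzyloxy)phenyl isopropylcarbamate F6. TBSOTf and TMEDA (Et2O, 0 °C to rt) should give 3,5-bis(benzyloxy)phenyl N-(tert-butyldimethylsilyl)-N-isopropylcarbamate F7. n-BuLi/TMEDA (−78 °C) followed by TMSCl should give 3,5-bis(benzyloxy)-2-(trimethylsilyl)phenyl N-(tert-butyldimethylsilyl)-N-isopropylcarbamate F8, lithiation being directed to the position between the carbamate and a benzyloxy group. NaHSO4 work-up should give 3,5-bis(benzyloxy)-2-(trimethylsilyl)phenyl isopropylcarbamate F9. DBU and Et2NH (MeCN, 40 °C) should release 3,5-bis(benzyloxy)-2-(trimethylsilyl)phenol F10, which is triflated in the same flask with PhNTf2 to give 5; steps 1 and 2 are both replaced.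

**Further compounds**

F1 | step 6 | (2S,3R)-2-(benzyloxy)-3-[4-(benzyloxy)phenyl]-3-[3,5-bis(benzyloxy)phenoxy]-N-methoxy-N-methylpropanamide | CON(C)C(=O)[C@@H](OCc1ccccc1)[C@H](Oc1cc(OCc2ccccc2)cc(OCc2ccccc2)c1)c1ccc(OCc2ccccc2)cc1
F2 | step 6 | (2S,3R)-2-(benzyloxy)-3-[4-(benzyloxy)phenyl]-3-[3,5-bis(benzyloxy)phenoxy]propanal | O=C[C@@H](OCc1ccccc1)[C@H](Oc1cc(OCc2ccccc2)cc(OCc2ccccc2)c1)c1ccc(OCc2ccccc2)cc1
F3 | step 6 | (2R,3R,4S)-3,5,7-tris(benzyloxy)-2-[4-(benzyloxy)phenyl]chroman-4-ol | O[C@H]1c2c(OCc3ccccc3)cc(OCc3ccccc3)cc2O[C@H](c2ccc(OCc3ccccc3)cc2)[C@@H]1OCc1ccccc1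
F4 | step 9 | (2R,3R,4R)-3,5,7-tris(benzyloxy)-2-[4-(benzyloxy)phenyl]-8-bromochroman-4-ol | O[C@@H]1c2c(OCc3ccccc3)cc(OCc3ccccc3)c(Br)c2O[C@H](c2ccc(OCc3ccccc3)cc2)[C@@H]1OCc1ccccc1
F5 | step 9 | 8-bromo nona-O-benzyl epiafzelechin-(4β→8)-epigallocatechin (bromine at C8 of the upper unit) | c1ccccc1COc1ccc([C@H]2Oc3c(Br)c(OCc4ccccc4)cc(OCc4ccccc4)c3[C@H](c3c(OCc4ccccc4)cc(OCc4ccccc4)c4c3O[C@H](c3cc(OCc5ccccc5)c(OCc5ccccc5)c(OCc5ccccc5)c3)[C@H](O)C4)[C@H]2OCc2ccccc2)cc1
F6 | step 1 | 3,5-bis(benzyloxy)phenyl isopropylcarbamate | CC(C)NC(=O)Oc1cc(OCc2ccccc2)cc(OCc2ccccc2)c1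
F7 | step 1 | 3,5-bis(benzyloxy)phenyl N-(tert-butyldimethylsilyl)-N-isopropylcarbamate | CC(C)N(C(=O)Oc1cc(OCc2ccccc2)cc(OCc2ccccc2)c1)[Si](C)(C)C(C)(C)C
F8 | step 1 | 3,5-bis(benzyloxy)-2-(trimethylsilyl)phenyl N-(tert-butyldimethylsilyl)-N-isopropylcarbamate | CC(C)N(C(=O)Oc1cc(OCc2ccccc2)cc(OCc2ccccc2)c1[Si](C)(C)C)[Si](C)(C)C(C)(C)C
F9 | step 1 | 3,5-bis(benzyloxy)-2-(trimethylsilyl)phenyl isopropylcarbamate | CC(C)NC(=O)Oc1cc(OCc2ccccc2)cc(OCc2ccccc2)c1[Si](C)(C)C
F10 | step 1 | 3,5-bis(benzyloxy)-2-(trimethylsilyl)phenol | Oc1cc(OCc2ccccc2)cc(OCc2ccccc2)c1[Si](C)(C)C
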